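**Retrosynthetic overview**
1. Target 17 ⇒ chloro lactone 16: C–O disconnection of the side-chain ester (carboxylate SN2 on a primary chloride).
2. 16 ⇒ lactone enol triflate 10 + (S)-secondary alkylzinc 15 (from 5-chloropentan-2-one): stereoretentive Negishi coupling makes the C5–C1′ bond.
3. 10 ⇒ acrylic acid 9: key C–O bond C7a–O by a carboxylate-directed γ-C(sp3)–H lactonization (new), closing the lactone (ring B) cis onto the cyclohexene (ring A).
4. 9 ⇒ (R)-carvone 1: α′-oxygenation/acylation (C4–O), conjugate reduction–triflation, isopropenyl → acrylic acid.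
5. Ring order: ring A comes with carvone (C3a stereocentre included); ring B is formed second, in step 6.

Assumption: the SMILES encodes (3aR,4S,7aR) in the ring and (S) at the side-chain carbon C1′ (benzofuranone numbering is used for ring atoms throughout); Me3SiCH2ZnBr·LiBr, the oxaziridine and the pyridone ligand are taken as available reagents.

**Route**

Step 1
Reactants: 1 (R)-(−)-carvone
Product: 4 (1S,6S)-3-methyl-2-oxo-6-(prop-1-en-2-yl)cyclohex-3-en-1-yl 2-methylpropanoate, via sodium dienolate 2 (not isolated), via sodium alkoxide 3 (not isolated)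
Conditions: NaN(SiMe3)2, THF, −78 °C; 2-(phenylsulfonyl)-3-phenyloxaziridine, −78 °C; then (iPrCO)2O, DMAP, −78 → 0 °C
Reagents that add atoms: 2-(phenylsulfonyl)-3-phenyloxaziridine, O=S(=O)(N1OC1c1ccccc1)c1ccccc1; isobutyric anhydride, CC(C)C(=O)OC(=O)C(C)C
Why: Kinetic α′-deprotonation gives the cross-conjugated dienolate, which is hydroxylated by the oxaziridine (Davis enolate oxidation) on the face anti to the neighbouring isopropenyl group, and the alkoxide is acylated in the same flask, so the new C4–O stereocentre is set trans to the isopropenyl group by substrate control (the minor cis epimer is removed by chromatography).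

Step 2
Reactants: 4 (1S,6S)-3-methyl-2-oxo-6-(prop-1-en-2-yl)cyclohex-3-en-1-yl 2-methylpropanoate
Product: 6 (1S,6S)-3-methyl-6-(prop-1-en-2-yl)-2-{[(trifluoromethyl)sulfonyl]oxy}cyclohex-2-en-1-yl 2-methylpropanoate, via lithium enolate 5 (not isolated)
Conditions: LiBH(s-Bu)3, THF, −78 °C; then N-(5-chloropyridin-2-yl)bis(trifluoromethanesulfonimide), −78 → −20 °C
Reagents that add atoms: N-(5-chloropyridin-2-yl)bis(trifluoromethanesulfonimide), O=S(=O)(N(c1ccc(Cl)cn1)S(=O)(=O)C(F)(F)F)C(F)(F)F
Why: Conjugate (1,4) reduction of the 2-methylcyclohexenone by the bulky borohydride gives the tetrasubstituted enolate regiospecifically at a temperature where the hindered ester is untouched, and O-sulfonylation (enol triflate formation) fixes the C5=C6 double bond without touching either stereocentre.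

Step 3
Reactants: 6 (1S,6S)-3-methyl-6-(prop-1-en-2-yl)-2-{[(trifluoromethyl)sulfonyl]oxy}cyclohex-2-en-1-yl 2-methylpropanoate
Product: 7 (1S,6S)-6-(3-chloroprop-1-en-2-yl)-3-methyl-2-{[(trifluoromethyl)sulfonyl]oxy}cyclohex-2-en-1-yl 2-methylpropanoate
Conditions: Ca(OCl)2, CO2 (solid), CH2Cl2/H2O, 0 °C
Reagents that add atoms: calcium hypochlorite, [Ca+2].[O-]Cl.[O-]Cl
Why: Ene-type allylic chlorination by HOCl generated in the flask attacks only the electron-rich 1,1-disubstituted isopropenyl double bond (the enol triflate is deactivated) and delivers the 2-(chloromethyl)vinyl group with allylic transposition, leaving both stereocentres untouched.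

Step 4
Reactants: 7 (1S,6S)-6-(3-chloroprop-1-en-2-yl)-3-methyl-2-{[(trifluoromethyl)sulfonyl]oxy}cyclohex-2-en-1-yl 2-methylpropanoate
Product: 8 (1S,6S)-3-methyl-6-(3-oxoprop-1-en-2-yl)-2-{[(trifluoromethyl)sulfonyl]oxy}cyclohex-2-en-1-yl 2-methylpropanoate
Conditions: N-methylmorpholine N-oxide, NaHCO3, MeCN, 55 °C
Reagents that add atoms: N-methylmorpholine N-oxide, C[N+]1([O-])CCOCC1
Why: Kornblum-type amine N-oxide oxidation, in which SN2 O-alkylation of the N-oxide by the allylic chloride and NaHCO3-mediated elimination of 4-methylmorpholine give the 2-substituted acrolein under conditions mild enough for the triflate and the ester.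

Step 5
Reactants: 8 (1S,6S)-3-methyl-6-(3-oxoprop-1-en-2-yl)-2-{[(trifluoromethyl)sulfonyl]oxy}cyclohex-2-en-1-yl 2-methylpropanoate
Product: 9 2-[(1S,2S)-4-methyl-2-(2-methylpropanoyloxy)-3-{[(trifluoromethyl)sulfonyl]oxy}cyclohex-3-en-1-yl]prop-2-enoic acid
Conditions: NaClO2, NaH2PO4, 2-methyl-2-butene, t-BuOH/H2O, 0 °C → rt
Reagents that add atoms: sodium chlorite, [Na+].[O-]Cl=O
Why: Pinnick oxidation turns the enal into the acrylic acid while 2-methyl-2-butene scavenges HOCl, so the alkenes, the triflate and the ester survive.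

Step 6
Reactants: 9 2-[(1S,2S)-4-methyl-2-(2-methylpropanoyloxy)-3-{[(trifluoromethyl)sulfonyl]oxy}cyclohex-3-en-1-yl]prop-2-enoic acid
Product: 10 (3aR,4S,7aR)-6-methyl-3-methylidene-2-oxo-5-{[(trifluoromethyl)sulfonyl]oxy}-2,3,3a,4,7,7a-hexahydro-1-benzofuran-4-yl 2-methylpropanoate
Conditions: Pd(OAc)2 (10 mol %), 6-(quinolin-8-yl)pyridin-2(1H)-one (20 mol %), t-BuOOH (70% aq, 2 equiv), CsOAc (0.5 equiv), (CF3)2CHOH, 60 °C
Reagents that add atoms: none
Why: Proposed new method: a carboxylate-directed γ-C(sp3)–H lactonization of a 2-alkylacrylic acid, in which the bound carboxylate of 9 places divalent palladium for pyridone-assisted concerted metalation–deprotonation of the C7a–H cis to the acrylate (C7a is the only γ-methylene, since the other γ-carbon C4 is an acyloxy-bearing methine and the β-carbon C3a is a methine) to give a six-membered palladacycle whose sp2 α-carbon copies the geometry of a 2-alkylbenzoic acid, after which t-BuOOH oxidises it to tetravalent palladium and C–O reductive elimination with retention closes the cis-fused lactone and sets C7a as R (the C7a–H anti to the axial acrylate cannot be reached by the chelate), while the electron-poor enol triflate is inert to divalent palladium; the closest known reaction types are the Pd-catalysed carboxylate-directed C(sp3)–H lactonization of 2-alkylbenzoic acids to phthalides and the ligand-enabled γ-methylene C–H lactonization of aliphatic carboxylic acids.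

Step 7
Reactants: 11 5-chloropentan-2-one
Product: 12 (2R)-5-chloropentan-2-ol
Conditions: alcohol dehydrogenase from Lactobacillus kefir, NADP+ (cat), i-PrOH, phosphate buffer pH 7, 30 °C
Reagents that add atoms: none
Why: Enzymatic asymmetric carbonyl reduction (anti-Prelog alcohol dehydrogenase with 2-propanol as the hydride source) sets the carbinol stereocentre as R in high enantiomeric excess and leaves the primary chloride alone.

Step 8
Reactants: 12 (2R)-5-chloropentan-2-ol
Product: 13 (2S)-5-chloro-2-iodopentane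
Conditions: PPh3, I2, imidazole, CH2Cl2, −20 → 0 °C
Reagents that add atoms: iodine, II
Why: Appel iodination, in which iodide displaces the alkoxyphosphonium leaving group by SN2 with inversion and so turns the (R)-alcohol into the (S)-iodide, the primary chloride being inert under these conditions.

Step 9
Reactants: 13 (2S)-5-chloro-2-iodopentane; 10 (3aR,4S,7aR)-6-methyl-3-methylidene-2-oxo-5-{[(trifluoromethyl)sulfonyl]oxy}-2,3,3a,4,7,7a-hexahydro-1-benzofuran-4-yl 2-methylpropanoate
Product: 16 (3aR,4S,7aR)-5-[(2S)-5-chloropentan-2-yl]-6-methyl-3-methylidene-2-oxo-2,3,3a,4,7,7a-hexahydro-1-benzofuran-4-yl 2-methylpropanoate, via (2S)-5-chloropentan-2-yllithium 14 (not isolated), via secondary alkylzinc reagent 15 (not isolated)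
Conditions: 13, t-BuLi (2.2 equiv), pentane/Et2O 3:2, −100 °C; Me3SiCH2ZnBr·LiBr, −100 → −30 °C; then 10, Pd(OAc)2 (5 mol %), CPhos (10 mol %), THF, −25 °C → rt
Reagents that add atoms: none
Why: Iodine–lithium exchange at −100 °C and transmetalation to zinc both go with retention, and the Negishi coupling (oxidative addition of zerovalent palladium into the C–OTf bond, transmetalation, reductive elimination) transfers the secondary alkyl group with retention, so the (S) side-chain stereocentre comes from 13 and the tetrasubstituted alkene is completed without touching the ring stereocentres.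

Step 10
Reactants: 16 (3aR,4S,7aR)-5-[(2S)-5-chloropentan-2-yl]-6-methyl-3-methylidene-2-oxo-2,3,3a,4,7,7a-hexahydro-1-benzofuran-4-yl 2-methylpropanoate
Product: 17 (4S)-4-[(3aR,4S,7aR)-6-methyl-3-methylidene-4-(2-methylpropanoyloxy)-2-oxo-2,3,3a,4,7,7a-hexahydro-1-benzofuran-5-yl]pentyl 2-methylpropanoate
Conditions: CsO2CCH(CH3)2 (3 equiv), DMF, 65 °C
Reagents that add atoms: cesium 2-methylpropanoate, CC(C)C(=O)[O-].[Cs+]
Why: SN2 esterification, in which the cesium carboxylate displaces the primary chloride in DMF to form the last C–O bond, and this weakly basic nucleophile neither adds to nor isomerises the α-methylene lactone, so no stereocentre is touched.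

**Compound list**
1 | (R)-(−)-carvone, (5R)-2-methyl-5-(prop-1-en-2-yl)cyclohex-2-en-1-one | C=C(C)[C@@H]1CC=C(C)C(=O)C1 | starting material
2 | sodium (3R)-6-methyl-3-(prop-1-en-2-yl)cyclohexa-1,5-dien-1-olate | C=C(C)[C@@H]1CC=C(C)C([O-])=C1.[Na+] | intermediate
3 | sodium (1S,6S)-3-methyl-2-oxo-6-(prop-1-en-2-yl)cyclohex-3-en-1-olate | C=C(C)[C@@H]1CC=C(C)C(=O)[C@H]1[O-].[Na+] | intermediate
4 | (1S,6S)-3-methyl-2-oxo-6-(prop-1-en-2-yl)cyclohex-3-en-1-yl 2-methylpropanoate (ester O trans to isopropenyl) | C=C(C)[C@@H]1CC=C(C)C(=O)[C@H]1OC(=O)C(C)C | intermediate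
5 | lithium (5S,6S)-2-methyl-6-(2-methylpropanoyloxy)-5-(prop-1-en-2-yl)cyclohex-1-en-1-olate | C=C(C)[C@@H]1CCC(C)=C([O-])[C@H]1OC(=O)C(C)C.[Li+] | intermediate
6 | (1S,6S)-3-methyl-6-(prop-1-en-2-yl)-2-{[(trifluoromethyl)sulfonyl]oxy}cyclohex-2-en-1-yl 2-methylpropanoate | C=C(C)[C@@H]1CCC(C)=C(OS(=O)(=O)C(F)(F)F)[C@H]1OC(=O)C(C)C | intermediate
7 | (1S,6S)-6-(3-chloroprop-1-en-2-yl)-3-methyl-2-{[(trifluoromethyl)sulfonyl]oxy}cyclohex-2-en-1-yl 2-methylpropanoate | C=C(CCl)[C@@H]1CCC(C)=C(OS(=O)(=O)C(F)(F)F)[C@H]1OC(=O)C(C)C | intermediate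
8 | (1S,6S)-3-methyl-6-(3-oxoprop-1-en-2-yl)-2-{[(trifluoromethyl)sulfonyl]oxy}cyclohex-2-en-1-yl 2-methylpropanoate | O=CC(=C)[C@@H]1CCC(C)=C(OS(=O)(=O)C(F)(F)F)[C@H]1OC(=O)C(C)C | intermediate
9 | 2-[(1S,2S)-4-methyl-2-(2-methylpropanoyloxy)-3-{[(trifluoromethyl)sulfonyl]oxy}cyclohex-3-en-1-yl]prop-2-enoic acid | OC(=O)C(=C)[C@@H]1CCC(C)=C(OS(=O)(=O)C(F)(F)F)[C@H]1OC(=O)C(C)C | intermediate
10 | (3aR,4S,7aR)-6-methyl-3-methylidene-2-oxo-5-{[(trifluoromethyl)sulfonyl]oxy}-2,3,3a,4,7,7a-hexahydro-1-benzofuran-4-yl 2-methylpropanoate (cis-fused lactone) | C=C1C(=O)O[C@@H]2CC(C)=C(OS(=O)(=O)C(F)(F)F)[C@@H](OC(=O)C(C)C)[C@H]12 | intermediate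
11 | 5-chloropentan-2-one | CC(=O)CCCCl | starting material
12 | (2R)-5-chloropentan-2-ol | O[C@H](C)CCCCl | intermediate
13 | (2S)-5-chloro-2-iodopentane | I[C@@H](C)CCCCl | intermediate
14 | (2S)-5-chloropentan-2-yllithium | [Li][C@@H](C)CCCCl | intermediate
15 | [(2S)-5-chloropentan-2-yl][(trimethylsilyl)methyl]zinc | C[Si](C)(C)C[Zn][C@@H](C)CCCCl | intermediate
16 | (3aR,4S,7aR)-5-[(2S)-5-chloropentan-2-yl]-6-methyl-3-methylidene-2-oxo-2,3,3a,4,7,7a-hexahydro-1-benzofuran-4-yl 2-methylpropanoate | C=C1C(=O)O[C@@H]2CC(C)=C([C@@H](C)CCCCl)[C@@H](OC(=O)C(C)C)[C@H]12 | intermediate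
17 | (4S)-4-[(3aR,4S,7aR)-6-methyl-3-methylidene-4-(2-methylpropanoyloxy)-2-oxo-2,3,3a,4,7,7a-hexahydro-1-benzofuran-5-yl]pentyl 2-methylpropanoate | C=C1C(=O)O[C@@H]2CC(C)=C([C@@H](C)CCCOC(=O)C(C)C)[C@@H](OC(=O)C(C)C)[C@H]12 | target

**Step count and risks**
Total step count: 10. Longest linear sequence: 8 steps (steps 1–6, 9, 10); the side-chain branch is steps 7–8.

Steps most likely to fail:

Step 6 (the proposed new C–H lactonization). β-Hydride elimination from the palladacycle or palladation of the vinylic C–H could win over lactonization. The fallback uses known chemistry, sets out from enal 8 and comes back at 10. Luche reduction (NaBH4, CeCl3·7H2O, MeOH, −40 °C) gives the allylic alcohol (1S,6S)-6-(3-hydroxyprop-1-en-2-yl)-3-methyl-2-{[(trifluoromethyl)sulfonyl]oxy}cyclohex-2-en-1-yl 2-methylpropanoate F1. A Suárez hypoiodite reaction (PhI(OAc)2, I2, cyclohexane, visible light) then forms the alkoxy radical, which takes the C7a hydrogen by 1,5-hydrogen transfer and closes the cis-fused cyclic ether (3aR,4S,7aR)-6-methyl-3-methylidene-5-{[(trifluoromethyl)sulfonyl]oxy}-2,3,3a,4,7,7a-hexahydro-1-benzofuran-4-yl 2-methylpropanoate F2. Allylic oxidation of the ether CH2 with CrO3·3,5-dimethylpyrazole (CH2Cl2, −20 °C) gives lactone 10.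

Step 9 (secondary alkyl Negishi coupling on a hindered tetrasubstituted enol triflate next to an α-methylene lactone). β-Hydride elimination or slow reductive elimination could erode yield or branching. The fallback sets out from 13 and 10 and comes back at 16. The organolithium 14, made as in step 9, is trapped with 5-chloro-1-aza-5-stannabicyclo[3.3.3]undecane to give, with retention, the isolable and configurationally stable azastannatrane 5-[(2S)-5-chloropentan-2-yl]-1-aza-5-stannabicyclo[3.3.3]undecane F3. This is coupled with 10 in a stereoretentive Stille reaction (Pd(dba)2, JackiePhos, CuCl, KF, MeCN, 60 °C) to give 16.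

Step 2 (enolate with a neighbouring ester). Acyl migration from the C4 oxygen to the enolate oxygen, or ester reduction, could compete. The fallback sets out from 4 and comes back at 6 and avoids any metal enolate. RhCl(PPh3)3-catalysed 1,4-hydrosilylation with Et3SiH (THF, 50 °C) gives the silyl enol ether (1S,6S)-3-methyl-6-(prop-1-en-2-yl)-2-[(triethylsilyl)oxy]cyclohex-2-en-1-yl 2-methylpropanoate F4. Fluoride-triggered sulfonylation (CsF, PhN(SO2CF3)2, 1,2-dimethoxyethane, rt) converts it into triflate 6.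

Further compounds
F1 | step 6 | (1S,6S)-6-(3-hydroxyprop-1-en-2-yl)-3-methyl-2-{[(trifluoromethyl)sulfonyl]oxy}cyclohex-2-en-1-yl 2-methylpropanoate | OCC(=C)[C@@H]1CCC(C)=C(OS(=O)(=O)C(F)(F)F)[C@H]1OC(=O)C(C)C
F2 | step 6 | (3aR,4S,7aR)-6-methyl-3-methylidene-5-{[(trifluoromethyl)sulfonyl]oxy}-2,3,3a,4,7,7a-hexahydro-1-benzofuran-4-yl 2-methylpropanoate | C=C1CO[C@@H]2CC(C)=C(OS(=O)(=O)C(F)(F)F)[C@@H](OC(=O)C(C)C)[C@H]12
F3 | step 9 | 5-[(2S)-5-chloropentan-2-yl]-1-aza-5-stannabicyclo[3.3.3]undecane | [Sn]12(CCCN(CCC1)CCC2)[C@@H](C)CCCCl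
F4 | step 2 | (1S,6S)-3-methyl-6-(prop-1-en-2-yl)-2-[(triethylsilyl)oxy]cyclohex-2-en-1-yl 2-methylpropanoate | C=C(C)[C@@H]1CCC(C)=C(O[Si](CC)(CC)CC)[C@H]1OC(=O)C(C)C
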